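**Remark:** ring atoms keep the target numbering throughout (C1 = carbinol carbon bearing C7H2OBz, C2 = CHOAc, C3 = CHOBz, C4=C5, C6 = ketone carbon; the target SMILES decodes to (1S,2S,3R) with C1-OH/C2-OAc cis and C2-OAc/C3-OBz trans). The ligand antipode needed in step 6 is assumed to be assigned by a test reaction, both antipodes being available.

## Structural features

The target is a single carbocycle, a cyclohex-2-enone (C6 ketone, C4=C5 alkene), whose three remaining ring carbons C1, C2 and C3 are contiguous oxygenated stereocentres. C1 is a fully substituted α-ketol carbon with a free tertiary hydroxyl and the exocyclic C7H2 benzoate; C2 carries the acetate, cis to the C1 hydroxyl; C3 carries the second benzoate, trans to the C2 acetate and allylic to C4=C5. Four oxygens on four neighbouring carbons are in four different states (free tertiary OH, acetate, secondary benzoate, primary benzoate), so acyl migration is a constant threat. The γ-acyloxy enone is base-sensitive (vinylogous loss of benzoate, then of acetic acid) and the tertiary α-ketol can undergo α-ketol shifts, so the enone should appear late. The real difficulty is the C1/C2/C3 triad: a quaternary carbinol that must be set relative to two differently acylated neighbours and in the absolute sense. The feature the key step exploits is a latent mirror plane through C1 and C4: without the oxygens at C2, C3 and C6 the ring is a 1-substituted cyclohexa-2,5-dien-1-ol in which C2=C3 and C6=C5 are enantiotopic, and C1 becomes stereogenic the moment one of them is oxidised. Because the C1 hydroxyl is allylic to both alkenes, it can steer an oxidant to its own face (the C1/C2 cis relationship), and opening the resulting oxirane at C3 with inversion gives the C2/C3 trans relationship.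

## Logic of the disconnections

**13 to 10 (through 12 and 11).** The C6–O bond is cut, the alkene is returned from C4=C5 to C5=C6 and a hydrogen is returned to C4. This keeps the fragile γ-acyloxy enone out of every step but the last. The gain is that 10 has a plain cis-alkene and no ketone. C1 carries no hydrogen, so an ene-type oxidation can only take a hydrogen from C4 and place oxygen on C6. The forward step demands ene reactivity from a cis-disubstituted, inductively deactivated alkene, and elimination of the peroxide must beat fragmentation of the C1–C6 bond.

**10 to 9.** The acetyl C–O bond at the C2 oxygen is cut. In 9 this is the only secondary hydroxyl, so the last acyl group to be placed needs no protecting group. The forward step must acylate a hindered secondary OH next to a free tertiary OH without benzoate migration from the C3 oxygen.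

**9 to 8 and 1.** The C3–O bond is cut. The trans C2/C3 pattern is what SN2 opening of a cis-fused oxirane gives, so two stereocentres and one ester collapse into one epoxide, and the benzoate comes from 1. The forward step must attack C3, not C2, with clean inversion.

**8 to 7 (key).** Both C–O bonds of the oxirane (C2–O and C3–O) are cut. All three stereocentres disappear together and the precursor 7 is achiral, with a mirror plane through C1 and C4. The forward step must deliver oxygen to the face of the C1 hydroxyl, choose one of two enantiotopic alkenes, and stop after one epoxidation.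

**7 to 6.** The benzoyl C–O bond at the C7 oxygen is cut, which leaves a simple diol. The forward step must acylate the primary OH in the presence of the acid-labile tertiary bis-allylic OH.

**6 to 5.** C7 is returned to the ester oxidation level. The forward step is a hydride reduction that must leave the skipped diene alone.

**5 to 3 (through 4).** The C1–O bond is cut, so the tertiary hydroxyl comes from oxidation of an ester enolate. The forward step demands reaction of the cross-conjugated enolate at C1 and not at C3 or C5.

**3 to 2 to 1.** The methyl ester C–O bond is cut, then the ring is rearomatised. 1 supplies all seven carbons of the target core (ring plus C7). The forward dearomatisation must give the 2,5-diene, not the conjugated isomer.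

## Other disconnections considered

**Alternative 1:** (the plan that comes to mind first, chiral pool) Cut the C1–C7 and C1–OH bonds, so that the quaternary centre is built last on a ring bought from (−)-quinic acid. Its trans-4,5-diol maps onto C3/C2 in the correct absolute sense once the carboxyl-bearing carbon is excised and the 3-hydroxyl eliminated, giving enone A1. The forward key step is α'-deprotonation of A1 at C1, followed by electrophilic hydroxylation and then an aldol reaction with formaldehyde. The carbanion at C1 has the C2 oxygen in the β-position, so E1cB loss and aromatisation compete directly. The quaternary centre needs two separate enolate events whose facial course rests on the C2 substituent alone. A1 costs about five steps and its protecting groups must later be exchanged for one acetate and one benzoate on two similar secondary hydroxyls. The chosen plan sets C1–C3 in one event, never forms an enolate next to a leaving group, and is shorter.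

**Alternative 2:** Cut C4=C5. The forward key step is ring-closing metathesis of the acyclic diene A2 with second-generation Grubbs catalyst. The metathesis closes the ring but creates none of the stereocentres. The whole C1–C3 triad, quaternary carbinol included, would have to be assembled in an open chain beforehand, one centre at a time and under protection. A2 also carries a polymerisable vinyl ketone and an ionisable allylic benzoate. The key step would solve the easy part of the problem at greater length.

**Alternative 3:** Cut C3–O and C6–O. The forward sequence starts from the dihydrodiol acid A3 (ipso,ortho cis-dihydroxylation of benzoic acid by a microbial dioxygenase). Singlet oxygen is added across C3 and C6 of a protected form of A3, and the peroxide bridge is opened by Kornblum–DeLaMare elimination towards the C6 ketone. The absolute configuration is dictated by the enzyme. The strains used for this oxidation are described as giving the (1S,2R) acid, the mirror image of A3, so the same operations would end at the enantiomer of 13. In addition the base must choose H6 over H3 in the peroxide opening, and a fermentation is required. The chosen plan starts from the same arene, reaches either antipode by choice of ligand, and places the C6 oxygen without any regiochemical choice.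

Key step: step 6

## Route

Step 1
Reactants: 1 benzoic acid
Product: 2 cyclohexa-2,5-diene-1-carboxylic acid
Conditions: Na, NH3(l), EtOH, −78 to −33 °C; NH4Cl; then aq. HCl
Reagents that add atoms: none
Why: Birch reduction of an electron-poor arene protonates the ipso and para carbons, so the two remaining alkenes flank C1 symmetrically and 2 is achiral with a mirror plane through C1 and C4.

Step 2
Reactants: 2 cyclohexa-2,5-diene-1-carboxylic acid
Product: 3 methyl cyclohexa-2,5-diene-1-carboxylate
Conditions: TMSCHN2, PhMe/MeOH, 0 °C
Reagents that add atoms: trimethylsilyldiazomethane C[Si](C)(C)C=[N+]=[N-]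
Why: Neutral O-methylation of the acid; the absence of base avoids conjugation of the skipped diene.

Step 3
Reactants: 3 methyl cyclohexa-2,5-diene-1-carboxylate
Product: 5 methyl 1-hydroxycyclohexa-2,5-diene-1-carboxylate, via potassium enolate 4 (not isolated)
Conditions: KN(SiMe3)2, THF, −78 °C; 2-(phenylsulfonyl)-3-phenyloxaziridine, −78 °C; AcOH
Reagents that add atoms: 2-(phenylsulfonyl)-3-phenyloxaziridine O=S(=O)(c1ccccc1)N1OC1c1ccccc1
Why: Electrophilic hydroxylation of an ester enolate by an N-sulfonyloxaziridine; the doubly allylic α-hydrogen is removed easily and the cross-conjugated enolate reacts at C1, as in Birch reductive alkylation, so the 2,5-diene is kept and no stereocentre is formed.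

Step 4
Reactants: 5 methyl 1-hydroxycyclohexa-2,5-diene-1-carboxylate
Product: 6 1-(hydroxymethyl)cyclohexa-2,5-dien-1-ol
Conditions: LiAlH4, THF, 0 °C; H2O, aq. NaOH work-up
Reagents that add atoms: none
Why: Hydride reduction of the ester to the primary alcohol; isolated alkenes are inert and the basic work-up protects the acid-labile tertiary bis-allylic alcohol.

Step 5
Reactants: 6 1-(hydroxymethyl)cyclohexa-2,5-dien-1-ol
Product: 7 (1-hydroxycyclohexa-2,5-dien-1-yl)methyl benzoate
Conditions: BzCl (1.05 equiv), pyridine, CH2Cl2, −20 °C
Reagents that add atoms: benzoyl chloride O=C(Cl)c1ccccc1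
Why: Kinetic acylation of the primary hydroxyl over the tertiary one under basic, non-ionising conditions; this places the C7 benzoate of the target at the outset.

Step 6
Reactants: 7 (1-hydroxycyclohexa-2,5-dien-1-yl)methyl benzoate
Product: 8 [(1S,2S,6S)-2-hydroxy-7-oxabicyclo[4.1.0]hept-3-en-2-yl]methyl benzoate (target numbering: C1 S, C2 S, C3 S; oxirane across C2–C3 on the face of the C1 hydroxyl)
Conditions: Hf(OtBu)4 (10 mol%), chiral bishydroxamic acid ligand from trans-cyclohexane-1,2-diamine (12 mol%), cumene hydroperoxide (1.1 equiv), 4 Å MS, PhMe, 0 °C
Reagents that add atoms: cumene hydroperoxide CC(C)(OO)c1ccccc1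
Why: Mechanism: the tertiary alkoxide of 7 and the hydroperoxide bind to the ligand-bound tetravalent hafnium centre, and the distal peroxide oxygen is passed within this complex to one of the two ring alkenes. The closest known reaction type is the hydroxyl-directed catalytic asymmetric epoxidation of tertiary allylic alcohols with metal–bishydroxamate catalysts, run here in the desymmetrising mode familiar from the Katsuki–Sharpless epoxidation of divinyl carbinols. The only ring closed is the oxirane, formed by concerted syn transfer of one oxygen atom to the C2=C3 π bond (spiro transition state), which gives a cis-fused 7-oxabicyclo[4.1.0]heptene. C2 and C3 are controlled by the metal–alkoxide tether, which can reach only the ring face that carries the C1 oxygen, so the oxirane is cis to the hydroxyl; C1 becomes stereogenic through the choice between the enantiotopic C2=C3 and C6=C5 alkenes, and this choice is made by the C2-symmetric ligand. The step needs enantiotopic-group selection and mono- over bis-epoxidation: the rigid ring holds both alkenes at the same distance from the bound alkoxide, so the ligand pocket is the sole differentiating element, and the oxidant is kept limiting. Any molecule epoxidised on the disfavoured alkene still carries the favoured one and should be oxidised on to the achiral bis-epoxide faster than the major product, so the enantiomeric purity of 8 is expected to rise with conversion. The basic alkoxide medium with molecular sieves avoids ionisation of the acid-labile bis-allylic alcohol and leaves the benzoate alone.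

Step 7
Reactants: 8 [(1S,2S,6S)-2-hydroxy-7-oxabicyclo[4.1.0]hept-3-en-2-yl]methyl benzoate; 1 benzoic acid
Product: 9 [(1S,5R,6S)-5-(benzoyloxy)-1,6-dihydroxycyclohex-2-en-1-yl]methyl benzoate (target numbering: C1 S, C2 S, C3 R)
Conditions: PhCO2H (1.5 equiv), Ti(OiPr)4 (1.5 equiv), CH2Cl2, rt; aq. tartaric acid work-up
Reagents that add atoms: benzoic acid (compound 1) O=C(O)c1ccccc1
Why: Ti(OiPr)4-mediated opening of a 2,3-epoxy alcohol by a carboxylic acid: tetravalent titanium bridges the C1 alkoxide and the cis oxirane oxygen and benzoate attacks C3 by SN2, the carbon remote from the quaternary and inductively deactivated C1 side. Inversion at C3 gives the C2/C3 trans arrangement (C3 becomes R) while the C–O bonds at C1 and C2 are untouched.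

Step 8
Reactants: 9 [(1S,5R,6S)-5-(benzoyloxy)-1,6-dihydroxycyclohex-2-en-1-yl]methyl benzoate
Product: 10 [(1S,5R,6S)-6-acetoxy-5-(benzoyloxy)-1-hydroxycyclohex-2-en-1-yl]methyl benzoate
Conditions: Ac2O (1.2 equiv), pyridine, DMAP (cat.), CH2Cl2, 0 °C
Reagents that add atoms: acetic anhydride CC(=O)OC(C)=O
Why: DMAP-catalysed acylation; the C2 hydroxyl is the only secondary one and the tertiary C1 hydroxyl should not react at 0 °C with a slight excess of anhydride; no stereocentre is touched.

Step 9
Reactants: 10 [(1S,5R,6S)-6-acetoxy-5-(benzoyloxy)-1-hydroxycyclohex-2-en-1-yl]methyl benzoate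
Product: 13 [(1S,2S,3R)-2-acetoxy-3-(benzoyloxy)-1-hydroxy-6-oxocyclohex-4-en-1-yl]methyl benzoate (2-O-acetylzeylenone), via allylic hydroperoxide 11 (not isolated), via allylic peracetate 12 (not isolated)
Conditions: O2, TPP (cat.), hν (visible), CCl4, 10 °C; then Ac2O, pyridine, DMAP (cat.), CH2Cl2, 0 °C
Reagents that add atoms: dioxygen O=O
Why: Schenck ene reaction: singlet oxygen can take an allylic hydrogen only from C4 because C1 has none, so oxygen arrives at C6 and the alkene moves to C4=C5 (the C6 configuration is irrelevant). Acetylation of 11 gives 12, which loses acetate on base-mediated removal of H6 (Kornblum–DeLaMare-type elimination) and unveils the enone under conditions the product tolerates.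

## Compound list

1 | benzoic acid | O=C(O)c1ccccc1 | starting material
2 | cyclohexa-2,5-diene-1-carboxylic acid | OC(=O)C1C=CCC=C1 | intermediate
3 | methyl cyclohexa-2,5-diene-1-carboxylate | COC(=O)C1C=CCC=C1 | intermediate
4 | potassium enolate of 3 | COC([O-])=C1C=CCC=C1.[K+] | intermediate
5 | methyl 1-hydroxycyclohexa-2,5-diene-1-carboxylate | COC(=O)C1(O)C=CCC=C1 | intermediate
6 | 1-(hydroxymethyl)cyclohexa-2,5-dien-1-ol | OCC1(O)C=CCC=C1 | intermediate
7 | (1-hydroxycyclohexa-2,5-dien-1-yl)methyl benzoate | O=C(OCC1(O)C=CCC=C1)c1ccccc1 | intermediate
8 | [(1S,2S,6S)-2-hydroxy-7-oxabicyclo[4.1.0]hept-3-en-2-yl]methyl benzoate | O[C@]1(COC(=O)c2ccccc2)C=CC[C@@H]2O[C@H]12 | intermediate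
9 | [(1S,5R,6S)-5-(benzoyloxy)-1,6-dihydroxycyclohex-2-en-1-yl]methyl benzoate | O[C@H]1[C@H](OC(=O)c2ccccc2)CC=C[C@]1(O)COC(=O)c1ccccc1 | intermediate
10 | [(1S,5R,6S)-6-acetoxy-5-(benzoyloxy)-1-hydroxycyclohex-2-en-1-yl]methyl benzoate | CC(=O)O[C@H]1[C@H](OC(=O)c2ccccc2)CC=C[C@]1(O)COC(=O)c1ccccc1 | intermediate
11 | [(1S,2S,3R,6R)-2-acetoxy-3-(benzoyloxy)-6-hydroperoxy-1-hydroxycyclohex-4-en-1-yl]methyl benzoate (epimer with OOH cis to the C1 hydroxyl shown; the C6 epimer converges) | CC(=O)O[C@H]1[C@H](OC(=O)c2ccccc2)C=C[C@@H](OO)[C@]1(O)COC(=O)c1ccccc1 | intermediate
12 | [(1S,2S,3R,6R)-2-acetoxy-6-(acetylperoxy)-3-(benzoyloxy)-1-hydroxycyclohex-4-en-1-yl]methyl benzoate | CC(=O)O[C@H]1[C@H](OC(=O)c2ccccc2)C=C[C@@H](OOC(C)=O)[C@]1(O)COC(=O)c1ccccc1 | intermediate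
13 | [(1S,2S,3R)-2-acetoxy-3-(benzoyloxy)-1-hydroxy-6-oxocyclohex-4-en-1-yl]methyl benzoate (2-O-acetylzeylenone) | CC(=O)O[C@H]1[C@H](OC(=O)c2ccccc2)C=CC(=O)[C@]1(O)COC(=O)c1ccccc1 | target

## Step count and least certain steps

Total step count: 9. Longest linear sequence: 9 steps from benzoic acid (1), which also serves as the nucleophile in step 7.

**Step 6 (key step).** The most likely failure is insufficient discrimination between the two enantiotopic alkenes. Both are cis-disubstituted, lie close to each other in a nearly flat ring, and the C7 benzoate carbonyl may compete for the metal. Over-oxidation to the achiral bis-epoxide, and metal-induced ionisation of the bis-allylic alcohol followed by loss of H4 to give an arene, would erode the yield. The fallback gives up asymmetric catalysis. It sets out from 7, which is epoxidised with VO(acac)2 (cat.) and tBuOOH (1.0 equiv) in CH2Cl2 at 0 °C. The same hydroxyl-directed delivery gives the cis-epoxy alcohol as the racemate, that is 8 together with its mirror image [(1R,2R,6R)-2-hydroxy-7-oxabicyclo[4.1.0]hept-3-en-2-yl]methyl benzoate F1. The conditions of step 7 then give 9 together with its mirror image [(1R,5S,6R)-5-(benzoyloxy)-1,6-dihydroxycyclohex-2-en-1-yl]methyl benzoate F2. The two are separated by preparative chromatography on a chiral stationary phase, and the route is rejoined at 9.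

**Step 9.** The most likely failure is a sluggish ene reaction. A cis-disubstituted cyclohexene flanked by electron-withdrawing oxygen substituents reacts slowly with singlet oxygen, so physical quenching and sensitiser bleaching can win. In the second half, Criegee- or Grob-type cleavage of the C1–C6 bond of the β-hydroxy peracetate can compete with removal of H6. The fallback replaces the ene reaction by an epoxide–selenide transposition and sets out from 10:
- Hydroxyl-directed epoxidation (mCPBA, NaHCO3, CH2Cl2, 0 °C) gives the 5,6-epoxide of 10 F3; its configuration is immaterial.
- PhSeSePh/NaBH4 in EtOH/THF buffered with AcOH opens the oxirane at C5, the carbon remote from the quaternary centre, to give the trans hydroxy selenide F4.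
- H2O2 in THF at 0 °C gives the selenoxide F5, which is not isolated. It undergoes syn elimination away from the carbinol carbon to give the C4=C5 allylic alcohol F6.
- MnO2 in CH2Cl2 oxidises the allylic C6 hydroxyl, and the route is rejoined at 13.

**Step 7.** The most likely failure is slow intermolecular delivery of benzoate. That would leave room for transfer of isopropoxide from titanium, ester exchange or migration of benzoate between neighbouring oxygens, and a Lewis-acid-induced 1,2-shift of the C1 vinyl group onto C2 with opening of the wrong C–O bond. The fallback separates ring opening from acylation and sets out from 8. Hydrolytic opening (cat. HClO4, THF/H2O, 0 °C), by attack of water at the less hindered C3 with inversion, gives the triol monobenzoate [(1S,5R,6S)-1,5,6-trihydroxycyclohex-2-en-1-yl]methyl benzoate F7. Benzoylation of the less hindered C3 hydroxyl (BzCl 1.0 equiv, 2,4,6-collidine, CH2Cl2, −40 °C) then rejoins the route at 9.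

## Further compounds

F1 | step 6 | [(1R,2R,6R)-2-hydroxy-7-oxabicyclo[4.1.0]hept-3-en-2-yl]methyl benzoate (mirror image of 8) | O[C@@]1(COC(=O)c2ccccc2)C=CC[C@H]2O[C@@H]12
F2 | step 6 | [(1R,5S,6R)-5-(benzoyloxy)-1,6-dihydroxycyclohex-2-en-1-yl]methyl benzoate (mirror image of 9) | O[C@@H]1[C@@H](OC(=O)c2ccccc2)CC=C[C@@]1(O)COC(=O)c1ccccc1
F3 | step 9 | 5,6-epoxide of 10, oxirane on the face of the C1 hydroxyl, C1–C3 as in 10 | CC(=O)O[C@H]1[C@H](OC(=O)c2ccccc2)C[C@H]2O[C@H]2[C@]1(O)COC(=O)c1ccccc1
F4 | step 9 | 6-hydroxy-5-(phenylselanyl) compound from F3, SePh trans to the C6 hydroxyl, C6 hydroxyl cis to the C1 hydroxyl, C1–C3 as in 10 | CC(=O)O[C@H]1[C@H](OC(=O)c2ccccc2)C[C@H]([Se]c2ccccc2)[C@@H](O)[C@]1(O)COC(=O)c1ccccc1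
F5 | step 9 | selenoxide of F4 (mixture at selenium, not isolated) | CC(=O)O[C@H]1[C@H](OC(=O)c2ccccc2)C[C@H]([Se](=O)c2ccccc2)[C@@H](O)[C@]1(O)COC(=O)c1ccccc1
F6 | step 9 | C6 alcohol corresponding to 13: C4=C5 allylic alcohol, C6 hydroxyl cis to the C1 hydroxyl, C1–C3 as in 13 | CC(=O)O[C@H]1[C@H](OC(=O)c2ccccc2)C=C[C@@H](O)[C@]1(O)COC(=O)c1ccccc1
F7 | step 7 | [(1S,5R,6S)-1,5,6-trihydroxycyclohex-2-en-1-yl]methyl benzoate | O[C@H]1[C@H](O)CC=C[C@]1(O)COC(=O)c1ccccc1
A1 | alternative 1 | (4R,5R)-4,5-bis[(tert-butyldimethylsilyl)oxy]cyclohex-2-en-1-one | CC(C)(C)[Si](C)(C)O[C@H]1[C@H](O[Si](C)(C)C(C)(C)C)C=CC(=O)C1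
A2 | alternative 2 | (4S,5S,6R)-5-acetoxy-6-(benzoyloxy)-4-[(benzoyloxy)methyl]-4-hydroxyocta-1,7-dien-3-one | C=CC(=O)[C@](O)(COC(=O)c1ccccc1)[C@@H](OC(C)=O)[C@H](OC(=O)c1ccccc1)C=C
A3 | alternative 3 | (1R,2S)-1,2-dihydroxycyclohexa-3,5-diene-1-carboxylic acid | O[C@H]1C=CC=C[C@]1(O)C(=O)O
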